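The runs stem from a simulated flask from invented constants, noise included.

At early times zeta and alpha both lose substrate, but zeta stops: 61.0% stands at 30.0 h and 60.0% at 40.0 h.

For whoever takes over: four flasks hold substrate, coupling partner, transfer agent and initiator, and differ in initiator charge c.

| flask | substrate | coupling partner | transfer agent | initiator | remark | time |
|---|---|---|---|---|---|---|
| zeta | 20 mM | 19 mM | 6 mM | 1.2 mM | run made earlier |  |
| alpha | 20 mM | 19 mM | 6 mM | 12 mM | run made earlier |  |
| south-east | 20 mM | 19.0 mM | 6.00 mM | 1.0 mM |  | 40 h |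
| east | 20 mM | 19.0 mM | 6.00 mM | 2.0 mM |  | 40 h |
| south | 20 mM | 19.0 mM | 6.00 mM | 4.0 mM |  | 40 h |
| north-east | 20 mM | 19.0 mM | 6.00 mM | 8.0 mM |  | 40 h |

| run | time / h | target / % | substrate / % |
|---|---|---|---|
| zeta | 2.50 | 6.8 | 90.3 |
| zeta | 8.00 | 16.2 | 76.4 |
| zeta | 15.0 | 19.2 | 65.6 |
| zeta | 20.0 | 21.1 | 63.0 |
| zeta | 30.0 | 21.8 | 61.0 |
| zeta | 40.0 | 21.5 | 60.0 |
| alpha | 3.00 | 50.6 | 13.9 |
| alpha | 5.00 | 55.3 | 0 |
| alpha | 8.00 | 52.9 | 0 |
| alpha | 15.0 | 48.5 | 1.3 |
| alpha | 25.0 | 47.3 | 0.1 |
| alpha | 40.0 | 42.7 | 0 |

(scatter of a reading: 1 percentage point)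

- amount of target at the end, in percent of the substrate charged for south-east, east, south, north-east, in this order
- the course of these numbers from the first flask to the last (rises, then falls / rises all the way / falls, then rises / hardly changes / falls all the way)

My reckoning treats each charge of initiator as consuming a fixed amount of substrate. Zeta then gives

c* = c(zeta) / (fraction of substrate consumed) = 3.00 mM

This c* is the exhaustion charge, the initiator charge that on this reckoning uses up the substrate charged. Below it, the reckoning puts the fraction of substrate left at 1 − c/c*. Zeta made target at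

s = 53.8% of the substrate consumed.

So south-east should end near 17.9% target and east near 35.8%.

South holds 4.0 mM, more initiator than c*, and north-east holds 8.0 mM. Add nothing to either. Alpha, also above c*, read 55.3% target at 5.00 h with substrate at 0%, then 42.7% at 40.0 h. Alpha's last reading stands lower than s, so my row rises, then falls.

The forecast gave 18.5%, 33%, 46% and 50%, and its course rises all the way: “so the row should still be rising, though the margin at the top is small”. The two part at north-east.

The flasks end at 17.8%, 35.9%, 49.6% and 45.3% target; the course rises, then falls.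

    target ⇌ isomer of the product (K = 0.440, k = 3.20 × 10⁻⁴ /min)
    initiator → 2 initiating radical (k = 0.00190 /min)
    substrate + second chain carrier → released group + first chain carrier (k = 3.80 × 10⁵ /M/min)
    2 idle radical → ended radicals (k = 4.20 × 10⁶ /M/s)
    2 first chain carrier → ended chains (k = 5.00 × 10⁸ /M/s)
    substrate + initiating radical → capped initiator + first chain carrier (k = 31000 /M/s)
    coupling partner + first chain carrier → target + second chain carrier (k = 2.70 × 10⁵ /M/min)
    transfer agent + first chain carrier → side product + idle radical (kL = 3.60 × 10⁵ /M/min)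

The row turns at an initiator charge of 3.0 mM. Reckoned from c*, south-east should keep 66.7% of its substrate, and it holds 66.2%. East should keep 33.3%, and it holds 32.1%.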